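**Plan**
Numbering: indane C1 carries the carbinol carbon Cα and ring D. C2 carries ring B (3,5-dioxygenated) and C3 carries ring C (4-oxygenated). Ring A is C3a–C7a, with oxygen on C4 and C6.
Retrosynthetic cuts, in order: six O–benzyl bonds; C1–C7a (ring closure); the oxirane oxygen across C1–Cα; C1=Cα; C2–ring B; C3–ring C; C2=C3; C3–C3a (formyl).
Enabling feature: C7a–C1–Cα–OH is a 2-arylethanol unit with aryl and hydroxyl anti, the retron of a trans-oxirane opened by an aryl carbanion. C7a is meta to both ring A oxygens and out of reach of electrophilic substitution, so it carries bromine from the start as a latent carbanion.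
Forward: the chain C3–C2–C1–Cα is grown linearly on ring A without making any ring. The five-membered ring closes in the penultimate step by strain-releasing 5-exo opening of the oxirane.
Stereochemistry: C3 comes from a rhodium/chiral diene 1,4-addition and C2 from an imidazolidinone/copper α-arylation. C1 and Cα come from Shi epoxidation of the E-alkene, followed by inversion at C1 and retention at Cα.
Benzyl ethers are used throughout, so the last step is neutral and the p-hydroxybenzylic alcohol never meets an acid.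

Key step: step 9

Assumption: 1, 4, 6, 8, 9 and 13 are taken as purchasable, and the diene ligand, the imidazolidinone and the fructose-derived ketone are taken as commercial catalysts.

**Step 1**
Reactants: 1 1,3-bis(benzyloxy)-5-bromobenzene
Product: 3 2,4-bis(benzyloxy)-6-bromobenzaldehyde, via aryl iminium chloride 2 (not isolated)
Conditions: POCl3, DMF, 0 → 80 °C; then H2O
Reagents that add atoms: N,N-dimethylformamide, CN(C)C=O; water, O; phosphoryl chloride, O=P(Cl)(Cl)Cl (chloride of 2 only)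
Why: Vilsmeier–Haack formylation, in which the chloroiminium ion attacks the position para to one benzyloxy group and ortho to the other (next to bromine) rather than the crowded site between the two ethers, and hydrolysis of 2 gives the aldehyde whose carbon becomes C3.

**Step 2**
Reactants: 3 2,4-bis(benzyloxy)-6-bromobenzaldehyde; 4 (triphenylphosphoranylidene)acetaldehyde
Product: 5 (E)-3-[2,4-bis(benzyloxy)-6-bromophenyl]prop-2-enal
Conditions: toluene, 90 °C
Reagents that add atoms: none
Why: Wittig reaction of a stabilised ylide, which is E-selective and adds the future C2 and C1 in one operation.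

**Step 3**
Reactants: 5 (E)-3-[2,4-bis(benzyloxy)-6-bromophenyl]prop-2-enal; 6 [4-(benzyloxy)phenyl]boronic acid
Product: 7 (3R)-3-[2,4-bis(benzyloxy)-6-bromophenyl]-3-[4-(benzyloxy)phenyl]propanal
Conditions: [RhCl(C2H4)2]2 (2.5 mol %), (1S,4S)-2,5-diphenylbicyclo[2.2.2]octa-2,5-diene (5.5 mol %), KOH (0.2 equiv), dioxane/H2O 10:1, 30 °C
Reagents that add atoms: none
Why: Hayashi–Miyaura reaction (asymmetric 1,4-addition of an arylboronic acid to an enal, chiral dienes suppressing 1,2-addition), in which the (S,S)-diene complex should bind the enal by the si face of the α-carbon so that ring C reaches the β-carbon face that gives (R)-C3, while the aryl bromide is inert to monovalent rhodium.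

**Step 4**
Reactants: 8 [3,5-bis(benzyloxy)phenyl]boronic acid; 9 (diacetoxyiodo)mesitylene
Product: 11 [3,5-bis(benzyloxy)phenyl](mesityl)iodonium trifluoromethanesulfonate, via iodonium tosylate 10 (not isolated)
Conditions: 9, TsOH·H2O, MeCN, rt; then 8, CH2Cl2, rt; then wash with aq CF3SO3Na
Reagents that add atoms: sodium trifluoromethanesulfonate, [Na+].[O-]S(=O)(=O)C(F)(F)F; 4-methylbenzenesulfonic acid, Cc1ccc(cc1)S(=O)(=O)O (anion of 10 only)
Why: Boron-to-iodine aryl transfer from a boronic acid to a hydroxy(tosyloxy)iodoarene made in the flask is ipso-specific, which puts trivalent iodine on the ring B carbon meta to both ethers, and mesityl is the ligand that is not transferred in step 5.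

**Step 5**
Reactants: 7 (3R)-3-[2,4-bis(benzyloxy)-6-bromophenyl]-3-[4-(benzyloxy)phenyl]propanal; 11 [3,5-bis(benzyloxy)phenyl](mesityl)iodonium trifluoromethanesulfonate
Product: 12 (2R,3R)-3-[2,4-bis(benzyloxy)-6-bromophenyl]-2-[3,5-bis(benzyloxy)phenyl]-3-[4-(benzyloxy)phenyl]propanal
Conditions: CuBr (10 mol %), (2S,5S)-5-benzyl-2-tert-butyl-3-methylimidazolidin-4-one·Cl3CCO2H (20 mol %), NaHCO3, toluene/Et2O 2:1, 23 °C
Reagents that add atoms: none
Why: Enantioselective α-arylation of an aldehyde by combined enamine and copper catalysis with a diaryliodonium salt, in which the E-enamine is shielded on the face of the benzyl and tert-butyl groups so that the aryl species of trivalent copper delivers ring B to the open face and sets (2R) in 12 (the future (S)-C2) under catalyst control, the weakly basic medium leaving the product unenolised.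

**Step 6**
Reactants: 13 1-(benzyloxy)-4-(chloromethyl)benzene
Product: 14 diethyl [4-(benzyloxy)benzyl]phosphonate
Conditions: P(OEt)3 (neat), 140 °C
Reagents that add atoms: triethyl phosphite, CCOP(OCC)OCC
Why: Michaelis–Arbuzov reaction of a reactive benzylic chloride.

**Step 7**
Reactants: 12 (2R,3R)-3-[2,4-bis(benzyloxy)-6-bromophenyl]-2-[3,5-bis(benzyloxy)phenyl]-3-[4-(benzyloxy)phenyl]propanal; 14 diethyl [4-(benzyloxy)benzyl]phosphonate
Product: 15 (1E,3R,4R)-4-[2,4-bis(benzyloxy)-6-bromophenyl]-3-[3,5-bis(benzyloxy)phenyl]-1,4-bis[4-(benzyloxy)phenyl]but-1-ene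
Conditions: 14, KN(SiMe3)2, THF, −78 °C; then 12, −78 °C → rt
Reagents that add atoms: none
Why: Horner–Wadsworth–Emmons olefination with a benzylic phosphonate carbanion gives the E-styrene, and adding 12 to the preformed potassium carbanion at −78 °C should outrun enolisation so that C2 is kept.

**Step 8**
Reactants: 15 (1E,3R,4R)-4-[2,4-bis(benzyloxy)-6-bromophenyl]-3-[3,5-bis(benzyloxy)phenyl]-1,4-bis[4-(benzyloxy)phenyl]but-1-ene
Product: 16 (2R,3R)-2-{(1R,2R)-2-[2,4-bis(benzyloxy)-6-bromophenyl]-1-[3,5-bis(benzyloxy)phenyl]-2-[4-(benzyloxy)phenyl]ethyl}-3-[4-(benzyloxy)phenyl]oxirane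
Conditions: 1,2:4,5-di-O-isopropylidene-β-D-erythro-hexo-2,3-diulo-2,6-pyranose (30 mol %), KHSO5 (as 2KHSO5·KHSO4·K2SO4), K2CO3, aq Na2B4O7 buffer (pH 10.5), Bu4NHSO4 (cat.), MeCN/CH2(OMe)2/H2O, 0 °C; chromatography on Et3N-deactivated silica
Reagents that add atoms: potassium peroxymonosulfate, [K+].[O-]S(=O)(=O)OO
Why: Shi epoxidation, in which the dioxirane of the D-fructose-derived ketone transfers oxygen to E-disubstituted styrenes through a spiro transition state to give the (R,R)-oxirane under reagent control, the basic buffer protecting the acid-sensitive p-alkoxyphenyl oxirane.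

**Step 9**
Reactants: 16 (2R,3R)-2-{(1R,2R)-2-[2,4-bis(benzyloxy)-6-bromophenyl]-1-[3,5-bis(benzyloxy)phenyl]-2-[4-(benzyloxy)phenyl]ethyl}-3-[4-(benzyloxy)phenyl]oxirane
Product: 19 (S)-[4-(benzyloxy)phenyl]{(1R,2S,3R)-4,6-bis(benzyloxy)-2-[3,5-bis(benzyloxy)phenyl]-3-[4-(benzyloxy)phenyl]-2,3-dihydro-1H-inden-1-yl}methanol, via aryllithium 17 (not isolated), via lithium alkoxide 18 (not isolated)
Conditions: t-BuLi (2.1 equiv), THF/Et2O, −78 °C, then → 0 °C; H2O
Reagents that add atoms: tert-butyllithium, [Li]C(C)(C)C (lithium of 17 and 18 only)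
Why: Bromine–lithium exchange at C7a, which at −78 °C is much faster than any attack of t-BuLi on the oxirane or the benzyl ethers (the second equivalent destroys t-BuBr), gives aryllithium 17, whose in-plane carbanion attacks the nearer oxirane carbon (future C1) from the side opposite to oxygen and releases the strain of the three-membered ring to give alkoxide 18, protonated on work-up. The closest known reaction type is the Parham cyclisation of o-bromoaryl-substituted alkyl oxiranes (anionic cyclialkylation by an internal electrophile). The five-membered ring closes in the 5-exo-tet mode, the breaking C1–O bond lying outside the new ring. C1 is set by inversion at the (R)-oxirane carbon (stereospecific SN2; the descriptor stays R only because the priorities change), Cα keeps the configuration written by the epoxidation because its C–O bond is not touched, and C2 and C3 are spectators, so the trans-oxirane of the E-alkene maps onto the required (1R,αS) pair with the side chain trans to ring B. The step needs attack at C1 rather than 6-endo attack at the benzylic Cα and substitution rather than base-induced isomerisation of the oxirane: the three-atom tether C3a–C3–C2 lets the carbanion line up only with the C1–O bond, no Lewis acid stronger than solvated lithium is present to develop cationic character at the p-alkoxybenzylic carbon, and the forming ring has all three substituents trans. The bromine, the only helper, sits on the one ring A carbon that is meta to both oxygens and leaves as LiBr, and the basic medium keeps the acid-labile benzylic alcohol from ionising.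

**Step 10**
Reactants: 19 (S)-[4-(benzyloxy)phenyl]{(1R,2S,3R)-4,6-bis(benzyloxy)-2-[3,5-bis(benzyloxy)phenyl]-3-[4-(benzyloxy)phenyl]-2,3-dihydro-1H-inden-1-yl}methanol
Product: 20 (1R,2S,3R)-2-(3,5-dihydroxyphenyl)-1-[(S)-hydroxy(4-hydroxyphenyl)methyl]-3-(4-hydroxyphenyl)-2,3-dihydro-1H-indene-4,6-diol
Conditions: H2 (1 atm), Pd/C (10 %), EtOAc/EtOH, rt
Reagents that add atoms: none
Why: Hydrogenolysis of the six aryl benzyl ethers in a neutral medium, in which a secondary benzylic alcohol is cleaved far more slowly, avoids every acid or Lewis acid that would ionise the p-hydroxybenzylic alcohol, and no stereocentre is touched.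

**Compound list**
1 | 1,3-bis(benzyloxy)-5-bromobenzene | Brc1cc(OCc2ccccc2)cc(OCc2ccccc2)c1 | starting material
2 | [2,4-bis(benzyloxy)-6-bromobenzylidene]dimethylammonium chloride | C[N+](C)=Cc1c(Br)cc(OCc2ccccc2)cc1OCc1ccccc1.[Cl-] | intermediate
3 | 2,4-bis(benzyloxy)-6-bromobenzaldehyde | O=Cc1c(Br)cc(OCc2ccccc2)cc1OCc1ccccc1 | intermediate
4 | (triphenylphosphoranylidene)acetaldehyde | O=CC=P(c1ccccc1)(c1ccccc1)c1ccccc1 | starting material
5 | (E)-3-[2,4-bis(benzyloxy)-6-bromophenyl]prop-2-enal | O=C/C=C/c1c(Br)cc(OCc2ccccc2)cc1OCc1ccccc1 | intermediate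
6 | [4-(benzyloxy)phenyl]boronic acid | OB(O)c1ccc(OCc2ccccc2)cc1 | starting material
7 | (3R)-3-[2,4-bis(benzyloxy)-6-bromophenyl]-3-[4-(benzyloxy)phenyl]propanal | c1ccccc1COc1ccc([C@H](c2c(OCc3ccccc3)cc(OCc3ccccc3)cc2Br)CC=O)cc1 | intermediate
8 | [3,5-bis(benzyloxy)phenyl]boronic acid | OB(O)c1cc(OCc2ccccc2)cc(OCc2ccccc2)c1 | starting material
9 | (diacetoxyiodo)mesitylene | CC(=O)OI(OC(C)=O)c1c(C)cc(C)cc1C | starting material
10 | [3,5-bis(benzyloxy)phenyl](mesityl)iodonium 4-methylbenzenesulfonate | Cc1cc(C)c([I+]c2cc(OCc3ccccc3)cc(OCc3ccccc3)c2)c(C)c1.Cc1ccc(S(=O)(=O)[O-])cc1 | intermediate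
11 | [3,5-bis(benzyloxy)phenyl](mesityl)iodonium trifluoromethanesulfonate | Cc1cc(C)c([I+]c2cc(OCc3ccccc3)cc(OCc3ccccc3)c2)c(C)c1.[O-]S(=O)(=O)C(F)(F)F | intermediate
12 | (2R,3R)-3-[2,4-bis(benzyloxy)-6-bromophenyl]-2-[3,5-bis(benzyloxy)phenyl]-3-[4-(benzyloxy)phenyl]propanal | c1ccccc1COc1ccc([C@H](c2c(OCc3ccccc3)cc(OCc3ccccc3)cc2Br)[C@H](c2cc(OCc3ccccc3)cc(OCc3ccccc3)c2)C=O)cc1 | intermediate
13 | 1-(benzyloxy)-4-(chloromethyl)benzene | ClCc1ccc(OCc2ccccc2)cc1 | starting material
14 | diethyl [4-(benzyloxy)benzyl]phosphonate | CCOP(=O)(Cc1ccc(OCc2ccccc2)cc1)OCC | intermediate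
15 | (1E,3R,4R)-4-[2,4-bis(benzyloxy)-6-bromophenyl]-3-[3,5-bis(benzyloxy)phenyl]-1,4-bis[4-(benzyloxy)phenyl]but-1-ene | c1ccccc1COc1ccc([C@H](c2c(OCc3ccccc3)cc(OCc3ccccc3)cc2Br)[C@H](c2cc(OCc3ccccc3)cc(OCc3ccccc3)c2)/C=C/c2ccc(OCc3ccccc3)cc2)cc1 | intermediate
16 | (2R,3R)-2-{(1R,2R)-2-[2,4-bis(benzyloxy)-6-bromophenyl]-1-[3,5-bis(benzyloxy)phenyl]-2-[4-(benzyloxy)phenyl]ethyl}-3-[4-(benzyloxy)phenyl]oxirane | c1ccccc1COc1ccc([C@H](c2c(OCc3ccccc3)cc(OCc3ccccc3)cc2Br)[C@H](c2cc(OCc3ccccc3)cc(OCc3ccccc3)c2)[C@H]2O[C@@H]2c2ccc(OCc3ccccc3)cc2)cc1 | intermediate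
17 | aryllithium from 16 (lithium in place of bromine, all four stereocentres as in 16) | c1ccccc1COc1ccc([C@H](c2c(OCc3ccccc3)cc(OCc3ccccc3)cc2[Li])[C@H](c2cc(OCc3ccccc3)cc(OCc3ccccc3)c2)[C@H]2O[C@@H]2c2ccc(OCc3ccccc3)cc2)cc1 | intermediate
18 | lithium alkoxide of 19 | c1ccccc1COc1ccc([C@@H]2c3c(OCc4ccccc4)cc(OCc4ccccc4)cc3[C@H]([C@H](O[Li])c3ccc(OCc4ccccc4)cc3)[C@H]2c2cc(OCc3ccccc3)cc(OCc3ccccc3)c2)cc1 | intermediate
19 | (S)-[4-(benzyloxy)phenyl]{(1R,2S,3R)-4,6-bis(benzyloxy)-2-[3,5-bis(benzyloxy)phenyl]-3-[4-(benzyloxy)phenyl]-2,3-dihydro-1H-inden-1-yl}methanol | c1ccccc1COc1ccc([C@@H]2c3c(OCc4ccccc4)cc(OCc4ccccc4)cc3[C@H]([C@H](O)c3ccc(OCc4ccccc4)cc3)[C@H]2c2cc(OCc3ccccc3)cc(OCc3ccccc3)c2)cc1 | intermediate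
20 | (1R,2S,3R)-2-(3,5-dihydroxyphenyl)-1-[(S)-hydroxy(4-hydroxyphenyl)methyl]-3-(4-hydroxyphenyl)-2,3-dihydro-1H-indene-4,6-diol | Oc1ccc([C@@H]2c3c(O)cc(O)cc3[C@H]([C@H](O)c3ccc(O)cc3)[C@H]2c2cc(O)cc(O)c2)cc1 | target

Total step count: 10. Longest linear sequence: 8 steps (1, 2, 3, 5, 7, 8, 9, 10).

**Steps most likely to fail**

Step 9. What may go wrong:
- The carbanion may attack the benzylic oxirane carbon (6-endo).
- Proton transfer or base-induced isomerisation may turn the oxirane into an allylic alkoxide.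
- The acid-sensitive oxirane may open prematurely during handling.

The fallback sets out from 15, comes back at 19 and does without the oxirane.
- t-BuLi (2.1 equiv, Et2O/pentane, −78 °C) converts 15 into the alkenyl-substituted aryllithium F1.
- On warming with TMEDA, F1 should add 5-exo-trig across the styrene double bond. This intramolecular carbolithiation has its regiochemistry enforced by benzylic stabilisation. It gives the benzylic organolithium F2, with the side chain trans to ring B.
- Trapping with 2-(benzenesulfonyl)-3-phenyloxaziridine gives the carbinol as a mixture of Cα epimers F3.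
- Dess–Martin oxidation gives the aryl indanyl ketone F4, in which trans-C1 is also the thermodynamic arrangement.
- Corey–Bakshi–Shibata reduction with the methyl oxazaborolidine (the enantiomer that furnishes the (S)-carbinol) and BH3·SMe2 sets Cα by reagent control and returns 19.

Step 5. What may go wrong:
- Enamine formation from the β,β-diaryl aldehyde may be slow.
- Facial selectivity may be poor if catalyst and C3 are mismatched.
- The C2 configuration may be lost by enolisation of the product.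

The fallback sets out from 7, comes back at 12 and replaces enamine catalysis by an oxazolidinone auxiliary.
- Pinnick oxidation (NaClO2, NaH2PO4, 2-methylbut-2-ene) gives the (3R)-diarylpropanoic acid F5.
- The pivaloyl mixed anhydride of F5 and lithiated 4-benzyl-1,3-oxazolidin-2-one (the enantiomer that delivers (2R) in the arylation) give the N-acyl oxazolidinone F6.
- Me3SiOSO2CF3/Et3N gives the Z-silyl ketene aminal F7.
- Cu(OSO2CF3)2 (10 mol %) and 11 in CH2Cl2 arylate the face opposite to the benzyl group to give the α-aryl imide F8.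
- LiBH4 releases the primary alcohol F9, and Dess–Martin oxidation returns 12.

Step 3. What may go wrong:
- Insertion into the enal may be sluggish because of the di-ortho-substituted β-aryl group.
- 1,2-Addition to the aldehyde may compete.
- Boronic acid 6 may undergo protodeboronation.

The fallback sets out from 3, comes back at 7 and replaces catalysis by auxiliary-controlled cuprate addition.
- Horner–Wadsworth–Emmons reaction of 3 with diethyl {2-oxo-2-[(4S)-2-oxo-4-phenyl-1,3-oxazolidin-3-yl]ethyl}phosphonate (LiCl, iPr2NEt, MeCN) gives the E-enoyl oxazolidinone F10.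
- 4-(Benzyloxy)phenylmagnesium bromide with CuBr·SMe2 (THF, −40 °C) adds to the chelated s-cis conformer opposite to the phenyl group to give the (3R)-adduct F11.
- LiBH4 gives the (3R)-diarylpropanol F12, and Dess–Martin oxidation returns 7.

**Further compounds**
F1 | step 9 | aryllithium from 15 (lithium in place of bromine) | c1ccccc1COc1ccc([C@H](c2c(OCc3ccccc3)cc(OCc3ccccc3)cc2[Li])[C@H](c2cc(OCc3ccccc3)cc(OCc3ccccc3)c2)/C=C/c2ccc(OCc3ccccc3)cc2)cc1
F2 | step 9 | benzylic organolithium of the all-trans indane (ring stereocentres as in 19, carbanion carbon labile) | c1ccccc1COc1ccc([C@@H]2c3c(OCc4ccccc4)cc(OCc4ccccc4)cc3[C@H](C([Li])c3ccc(OCc4ccccc4)cc3)[C@H]2c2cc(OCc3ccccc3)cc(OCc3ccccc3)c2)cc1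
F3 | step 9 | 19 and its Cα epimer as a mixture | c1ccccc1COc1ccc([C@@H]2c3c(OCc4ccccc4)cc(OCc4ccccc4)cc3[C@H](C(O)c3ccc(OCc4ccccc4)cc3)[C@H]2c2cc(OCc3ccccc3)cc(OCc3ccccc3)c2)cc1
F4 | step 9 | [4-(benzyloxy)phenyl]{(1R,2S,3R)-4,6-bis(benzyloxy)-2-[3,5-bis(benzyloxy)phenyl]-3-[4-(benzyloxy)phenyl]-2,3-dihydro-1H-inden-1-yl}methanone | c1ccccc1COc1ccc([C@@H]2c3c(OCc4ccccc4)cc(OCc4ccccc4)cc3[C@H](C(=O)c3ccc(OCc4ccccc4)cc3)[C@H]2c2cc(OCc3ccccc3)cc(OCc3ccccc3)c2)cc1
F5 | step 5 | (3R)-3-[2,4-bis(benzyloxy)-6-bromophenyl]-3-[4-(benzyloxy)phenyl]propanoic acid | c1ccccc1COc1ccc([C@H](c2c(OCc3ccccc3)cc(OCc3ccccc3)cc2Br)CC(=O)O)cc1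
F6 | step 5 | 4-benzyl-3-{(3R)-3-[2,4-bis(benzyloxy)-6-bromophenyl]-3-[4-(benzyloxy)phenyl]propanoyl}-1,3-oxazolidin-2-one (the structures of F6–F8 do not show the hand of the auxiliary) | c1ccccc1COc1ccc([C@H](c2c(OCc3ccccc3)cc(OCc3ccccc3)cc2Br)CC(=O)N2C(Cc3ccccc3)COC2=O)cc1
F7 | step 5 | Z-trimethylsilyl ketene aminal of F6 | c1ccccc1COc1ccc([C@H](c2c(OCc3ccccc3)cc(OCc3ccccc3)cc2Br)/C=C(\O[Si](C)(C)C)N2C(Cc3ccccc3)COC2=O)cc1
F8 | step 5 | 4-benzyl-3-{(2R,3R)-3-[2,4-bis(benzyloxy)-6-bromophenyl]-2-[3,5-bis(benzyloxy)phenyl]-3-[4-(benzyloxy)phenyl]propanoyl}-1,3-oxazolidin-2-one | c1ccccc1COc1ccc([C@H](c2c(OCc3ccccc3)cc(OCc3ccccc3)cc2Br)[C@H](c2cc(OCc3ccccc3)cc(OCc3ccccc3)c2)C(=O)N2C(Cc3ccccc3)COC2=O)cc1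
F9 | step 5 | (2R,3R)-3-[2,4-bis(benzyloxy)-6-bromophenyl]-2-[3,5-bis(benzyloxy)phenyl]-3-[4-(benzyloxy)phenyl]propan-1-ol | c1ccccc1COc1ccc([C@H](c2c(OCc3ccccc3)cc(OCc3ccccc3)cc2Br)[C@H](c2cc(OCc3ccccc3)cc(OCc3ccccc3)c2)CO)cc1
F10 | step 3 | (4S)-3-{(E)-3-[2,4-bis(benzyloxy)-6-bromophenyl]prop-2-enoyl}-4-phenyl-1,3-oxazolidin-2-one | O=C(/C=C/c1c(Br)cc(OCc2ccccc2)cc1OCc1ccccc1)N1[C@@H](c2ccccc2)COC1=O
F11 | step 3 | (4S)-3-{(3R)-3-[2,4-bis(benzyloxy)-6-bromophenyl]-3-[4-(benzyloxy)phenyl]propanoyl}-4-phenyl-1,3-oxazolidin-2-one | c1ccccc1COc1ccc([C@H](c2c(OCc3ccccc3)cc(OCc3ccccc3)cc2Br)CC(=O)N2[C@@H](c3ccccc3)COC2=O)cc1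
F12 | step 3 | (3R)-3-[2,4-bis(benzyloxy)-6-bromophenyl]-3-[4-(benzyloxy)phenyl]propan-1-ol | c1ccccc1COc1ccc([C@H](c2c(OCc3ccccc3)cc(OCc3ccccc3)cc2Br)CCO)cc1
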